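**Retrosynthetic overview**

1. Ring numbering: C1 (oxirane CH), C2 (CH2), C3 (CH–O-angeloyl), C4 (oxirane C–CH3), C5 (oxirane CH), C6 (CH2), C7 (CH–isopropenyl), C8 (CH–O-angeloyl), C9 (CH–OAc), C10 (oxirane C–CH3). The plan rests on the C3 carbinol being bonded to C4 of the cis-fused 4,5-oxirane, that is to one carbon of a former Z-alkene C4=C5 inside the ten-membered carbocycle.
2. Target ⇒ O3 angeloylation and hydroxyl-guided peracid epoxidation of C4=C5 ⇒ ten-membered Z-allylic alcohol ⇒ C3–C4 disconnection (intramolecular Nozaki–Hiyama–Kishi) ⇒ open-chain Z-alkenyl iodide (C4) / aldehyde (C3) that already carries the 1,10-oxirane, the O9 acetate and the O8 angelate.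
3. Alkenyl iodide ⇒ α-iodo-Wittig olefination of a C5 aldehyde; C7–C8 ⇒ Z-allylboration of a C8 α-acetoxy aldehyde, which sets C7 and C8 together.
4. C8 aldehyde ⇒ ozonolysis of the vinyl adduct of a C9 epoxy aldehyde, itself from Still–Gennari olefination and Sharpless epoxidation (C1, C10); Z-allylboronate ⇒ Z-alkenyl iodide + ClCH2Bpin.
5. Ring order: 1,10-oxirane (step 4), ten-membered carbocycle (step 19), 4,5-oxirane (step 20).

Key step: step 19

Assumption (chemistry): the chromium-mediated ring closure of step 19 is taken to attack the Re face of the C3 aldehyde and give the 3S carbinol (O3 on the ring face that also carries O8 and O9); the first fallback covers the opposite outcome.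

Abbreviations: TBS = tert-butyldimethylsilyl; PMB = 4-methoxybenzyl; Bpin = 4,4,5,5-tetramethyl-1,3,2-dioxaborolan-2-yl. Open-chain compounds 21 and 24–29 are described with the ring numbering above.

**Route**

Step 1
Reactants: 1 3-[(tert-butyldimethylsilyl)oxy]propan-1-ol
Product: 2 3-[(tert-butyldimethylsilyl)oxy]propanal
Conditions: TEMPO (10 mol%), PhI(OAc)2, CH2Cl2, rt
Reagents that add atoms: none
Why: TEMPO (oxoammonium) oxidation of a primary alcohol stops at the aldehyde and leaves the silyl ether untouched.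

Step 2
Reactants: 2 3-[(tert-butyldimethylsilyl)oxy]propanal; 3 ethyl 2-[bis(2,2,2-trifluoroethoxy)phosphoryl]propanoate
Product: 5 ethyl (2Z)-5-[(tert-butyldimethylsilyl)oxy]-2-methylpent-2-enoate, via potassium phosphonate carbanion 4 (not isolated)
Conditions: KN(SiMe3)2, 18-crown-6, THF, −78 °C; then 2
Reagents that add atoms: none
Why: Still–Gennari olefination, in which the electron-poor bis(trifluoroethyl) phosphonate eliminates from the kinetic adduct and gives the Z-trisubstituted enoate, placing the future C9 cis to C2 across C10=C1.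

Step 3
Reactants: 5 ethyl (2Z)-5-[(tert-butyldimethylsilyl)oxy]-2-methylpent-2-enoate
Product: 6 (2Z)-5-[(tert-butyldimethylsilyl)oxy]-2-methylpent-2-en-1-ol
Conditions: i-Bu2AlH (2.2 equiv), CH2Cl2, −78 °C
Reagents that add atoms: none
Why: Aluminium hydride 1,2-reduction of the enoate gives the allylic alcohol without touching the alkene geometry.

Step 4
Reactants: 6 (2Z)-5-[(tert-butyldimethylsilyl)oxy]-2-methylpent-2-en-1-ol
Product: 7 [(2S,3R)-3-{2-[(tert-butyldimethylsilyl)oxy]ethyl}-2-methyloxiran-2-yl]methanol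
Conditions: Ti(Oi-Pr)4 (10 mol%), L-(+)-diethyl tartrate (12 mol%), t-BuOOH, 4 Å MS, CH2Cl2, −20 °C
Reagents that add atoms: tert-butyl hydroperoxide CC(C)(C)OO
Why: Sharpless asymmetric epoxidation, in which Ti(Oi-Pr)4 with L-(+)-diethyl tartrate delivers oxygen to the alkene face that gives the (2S,3R)-epoxy alcohol, as with other Z-allylic alcohols, and so sets C10 and C1 while the Z geometry fixes the cis oxirane.

Step 5
Reactants: 7 [(2S,3R)-3-{2-[(tert-butyldimethylsilyl)oxy]ethyl}-2-methyloxiran-2-yl]methanol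
Product: 8 (2R,3R)-3-{2-[(tert-butyldimethylsilyl)oxy]ethyl}-2-methyloxirane-2-carbaldehyde
Conditions: TEMPO (10 mol%), PhI(OAc)2, CH2Cl2, rt
Reagents that add atoms: none
Why: TEMPO oxidation gives the epoxy aldehyde, which cannot epimerise because its α-carbon is quaternary.

Step 6
Reactants: 8 (2R,3R)-3-{2-[(tert-butyldimethylsilyl)oxy]ethyl}-2-methyloxirane-2-carbaldehyde; 9 vinylmagnesium bromide
Product: 11 (1S)-1-[(2R,3R)-3-{2-[(tert-butyldimethylsilyl)oxy]ethyl}-2-methyloxiran-2-yl]prop-2-en-1-yl acetate, via bromomagnesium alkoxide 10 (not isolated)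
Conditions: 9 (1.3 equiv), THF, −78 °C; then Ac2O (3 equiv), DMAP (cat.), −78 → 0 °C
Reagents that add atoms: acetic anhydride CC(=O)OC(C)=O
Why: Non-chelated Grignard 1,2-addition under Felkin–Anh/Cornforth control, in which the carbonyl lies anti to the oxirane C–O bond and the vinyl group enters on the side away from the cis C2 chain of the neighbouring oxirane carbon, should set C9 as the anti (1S) carbinol, which is trapped in the same flask as its acetate.

Step 7
Reactants: 11 (1S)-1-[(2R,3R)-3-{2-[(tert-butyldimethylsilyl)oxy]ethyl}-2-methyloxiran-2-yl]prop-2-en-1-yl acetate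
Product: 13 (1R)-1-[(2R,3R)-3-{2-[(tert-butyldimethylsilyl)oxy]ethyl}-2-methyloxiran-2-yl]-2-oxoethyl acetate, via ozonide 12 (not isolated)
Conditions: O3, CH2Cl2, −78 °C; then PPh3, −78 °C → rt; used crude
Reagents that add atoms: ozone [O-][O+]=O
Why: Ozonolysis with reductive work-up cleaves the only alkene to the C8 aldehyde under neutral conditions, so the base-sensitive α-acetoxy centre C9 (next to the oxirane) is preserved.

Step 8
Reactants: 14 3-[(4-methoxybenzyl)oxy]propan-1-ol
Product: 15 3-[(4-methoxybenzyl)oxy]propanal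
Conditions: TEMPO (10 mol%), PhI(OAc)2, CH2Cl2, rt
Reagents that add atoms: none
Why: TEMPO oxidation of the primary alcohol gives the aldehyde and tolerates the benzylic ether.

Step 9
Reactants: 15 3-[(4-methoxybenzyl)oxy]propanal
Product: 16 1-({[(3Z)-4-iodopent-3-en-1-yl]oxy}methyl)-4-methoxybenzene
Conditions: [Ph3PEt]I, n-BuLi, THF, 0 °C; I2, −78 °C; NaN(SiMe3)2, −20 °C; then 15, −78 °C → rt
Reagents that add atoms: ethyltriphenylphosphonium iodide CC[P+](c1ccccc1)(c1ccccc1)c1ccccc1.[I-]; iodine II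
Why: Wittig olefination with the α-iodoethylidene ylide (Stork–Zhao type) reacts under kinetic control and gives the Z-2-iodoalkene with iodine cis to the chain.

Step 10
Reactants: 16 1-({[(3Z)-4-iodopent-3-en-1-yl]oxy}methyl)-4-methoxybenzene; 17 2-(chloromethyl)-4,4,5,5-tetramethyl-1,3,2-dioxaborolane
Product: 20 2-[(2Z)-5-[(4-methoxybenzyl)oxy]-2-methylpent-2-en-1-yl]-4,4,5,5-tetramethyl-1,3,2-dioxaborolane, via alkenyllithium 18 (not isolated), via chloromethyl boronate complex 19 (not isolated)
Conditions: t-BuLi (2.0 equiv), Et2O, −78 °C; then 17, −78 °C → rt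
Reagents that add atoms: none
Why: Iodine–lithium exchange with retention of alkene geometry followed by a Matteson-type homologation, in which the alkenyl group of complex 19 migrates from boron to carbon with loss of chloride, gives the Z-allylboronate (CH2B cis to the chain).

Step 11
Reactants: 13 (1R)-1-[(2R,3R)-3-{2-[(tert-butyldimethylsilyl)oxy]ethyl}-2-methyloxiran-2-yl]-2-oxoethyl acetate; 20 2-[(2Z)-5-[(4-methoxybenzyl)oxy]-2-methylpent-2-en-1-yl]-4,4,5,5-tetramethyl-1,3,2-dioxaborolane
Product: 21 coupling product: chain C5–C3 with 5-O-PMB; (7R)-isopropenyl; (8S)-OH; (9S)-OAc; (1R,10R)-1,10-oxirane; 3-O-TBS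
Conditions: toluene (1 M), 4 Å MS, rt, 48 h; then aq. NaHCO3
Reagents that add atoms: none
Why: Allylboration through a closed Zimmerman–Traxler chair, in which the Z-boronate gives the 7,8-syn relationship and attack anti to the α-acetoxy group (Felkin–Anh/Cornforth, the sense that Z-γ-substituted boronates reinforce) gives 8,9-anti, should set C7 (R) and C8 (S) together and create the isopropenyl group by allylic transposition.

Step 12
Reactants: 22 angelic acid [(2Z)-2-methylbut-2-enoic acid]
Product: 23 (2Z)-2-methylbut-2-enoic 2,4,6-trichlorobenzoic anhydride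
Conditions: 2,4,6-trichlorobenzoyl chloride (1.0 equiv), Et3N (1.05 equiv), toluene, 0 °C → rt; filtered under argon and kept as a toluene stock solution at −20 °C
Reagents that add atoms: 2,4,6-trichlorobenzoyl chloride O=C(Cl)c1c(Cl)cc(Cl)cc1Cl
Why: Yamaguchi-type activation, in which the triethylammonium carboxylate of 22 displaces chloride from the hindered aroyl chloride at room temperature, gives the mixed anhydride with the Z geometry intact, and one batch, freed of the ammonium salt by filtration, serves steps 13 and 21.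

Step 13
Reactants: 21 coupling product (8-OH); 23 (2Z)-2-methylbut-2-enoic 2,4,6-trichlorobenzoic anhydride
Product: 24 8-O-angeloyl ester of 21
Conditions: 23 (3 equiv, toluene stock solution), Et3N (1.5 equiv), toluene, 70 °C
Reagents that add atoms: none
Why: Yamaguchi-type mixed-anhydride esterification, in which the alcohol attacks the less hindered angeloyl carbonyl of 23, is run without a nucleophilic catalyst to avoid the addition–elimination that turns angelates into tiglates, and acylating O8 at once forestalls acetyl migration from O9.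

Step 14
Reactants: 24 8-O-angeloyl ester (5-O-PMB; 3-O-TBS)
Product: 25 C5 primary alcohol (8-O-angeloyl; 9-OAc; 3-O-TBS)
Conditions: DDQ, CH2Cl2/pH 7 buffer (10:1), 0 °C → rt
Reagents that add atoms: none
Why: Oxidative cleavage of the 4-methoxybenzyl ether by DDQ (benzylic hydride abstraction, hydrolysis of the oxocarbenium ion) is orthogonal to the silyl ether, both esters, the oxirane and the isopropenyl group.

Step 15
Reactants: 25 C5 primary alcohol
Product: 26 C5 aldehyde (8-O-angeloyl; 9-OAc; 3-O-TBS)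
Conditions: Dess–Martin periodinane, pyridine, CH2Cl2, 0 °C → rt
Reagents that add atoms: none
Why: Buffered Dess–Martin oxidation gives the aldehyde without disturbing C7 or the esters.

Step 16
Reactants: 26 C5 aldehyde
Product: 27 (4Z)-alkenyl iodide I–C4(CH3)=C5H–C6 (8-O-angeloyl; 9-OAc; 3-O-TBS)
Conditions: [Ph3PEt]I, n-BuLi, THF, 0 °C; I2, −78 °C; NaN(SiMe3)2, −20 °C; then 26, −78 °C → 0 °C
Reagents that add atoms: ethyltriphenylphosphonium iodide CC[P+](c1ccccc1)(c1ccccc1)c1ccccc1.[I-]; iodine II
Why: Wittig olefination with the α-iodoethylidene ylide fixes the Z geometry of C4=C5 (iodine cis to C6) before ring closure, and the ylide is not basic enough to enolise the acetate or open the oxirane at low temperature.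

Step 17
Reactants: 27 (4Z)-alkenyl iodide (3-O-TBS)
Product: 28 C3 primary alcohol of the (4Z)-alkenyl iodide
Conditions: HF·pyridine, pyridine, THF, 0 °C → rt
Reagents that add atoms: none
Why: Fluoride-mediated desilylation with pyridine-buffered HF·pyridine removes the primary silyl ether and leaves the oxirane, both esters and the alkenyl iodide intact.

Step 18
Reactants: 28 C3 primary alcohol
Product: 29 (4Z)-alkenyl iodide C3 aldehyde with (1R,10R)-oxirane; (9S)-OAc; (8S)-O-angeloyl; (7R)-isopropenyl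
Conditions: Dess–Martin periodinane, pyridine, CH2Cl2, 0 °C; filtered and used at once
Reagents that add atoms: none
Why: Dess–Martin oxidation under mild buffered conditions gives the β,γ-epoxy aldehyde, which is not stored because base would open the oxirane by β-elimination.

Step 19
Reactants: 29 (4Z)-alkenyl iodide C3 aldehyde
Product: 31 (1R,3S,4Z,7R,8S,9S,10R)-9-acetoxy-1,10-epoxy-3-hydroxy-4,10-dimethyl-7-(prop-1-en-2-yl)cyclodec-4-en-8-yl (2Z)-2-methylbut-2-enoate, via alkenylchromium dichloride 30 (not isolated)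
Conditions: CrCl2 (10 equiv), NiCl2 (0.1 equiv), degassed DMSO, slow addition of 29 to 2 mM, rt
Reagents that add atoms: none
Why: CrCl2 (divalent chromium) reduces NiCl2 to zerovalent nickel, which inserts into the C4–iodine bond with retention of the Z geometry; transmetallation gives alkenylchromium 30 (trivalent chromium), whose carbon–chromium bond adds to the chromium-bound C3 aldehyde, and the chromium alkoxide is hydrolysed on work-up. This is an intramolecular Nozaki–Hiyama–Kishi coupling of an alkenyl iodide with an aldehyde, a known way to close medium and large carbocycles. The one new ring, the ten-membered carbocycle, closes in the 10-exo-trig mode by forming C3–C4, and slow addition at high dilution keeps closure ahead of intermolecular coupling. C3 is the only new stereocentre and is under substrate control: the aldehyde C–H bond has to lie in the alkene plane to avoid allylic strain with C6, so C2 and the chromium-bound oxygen take the two alkene faces, and the fold of the C6–C10 tether with the C7 isopropenyl group pseudo-equatorial is taken to expose the Re face, which gives 3S. The step needs retention of the Z geometry, which the preformed alkenyl iodide secures, and attack at the aldehyde only, which the weakly basic, carbonyl-selective organochromium reagent secures in the presence of the acetate, the angelate, the oxirane and the enolisable β,γ-epoxy aldehyde.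

Step 20
Reactants: 31 ten-membered Z-allylic alcohol
Product: 32 (1R,3S,4R,5S,7R,8S,9S,10R)-9-acetoxy-1,10:4,5-diepoxy-3-hydroxy-4,10-dimethyl-7-(prop-1-en-2-yl)cyclodecan-8-yl (2Z)-2-methylbut-2-enoate
Conditions: mCPBA (1.05 equiv), CH2Cl2/0.5 M aq. NaHCO3, −20 → 0 °C
Reagents that add atoms: 3-chloroperbenzoic acid OOC(=O)c1cccc(Cl)c1
Why: Prilezhaev epoxidation, in which the peracid, hydrogen-bonded to O3–H, attacks the trisubstituted C4=C5 bond from the ring periphery while the C3–H bond lies in the alkene plane, should give the cis-fused oxirane trans to O3 across the ring, as peracids do with eight- and nine-membered (Z)-cycloalk-2-enols; the isopropenyl group reacts more slowly and the angelate not at all.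

Step 21
Reactants: 32 diepoxy alcohol; 23 (2Z)-2-methylbut-2-enoic 2,4,6-trichlorobenzoic anhydride
Product: 33 (1R,3S,4S,5S,7R,8S,9S,10R)-9-acetoxy-1,10:4,5-diepoxy-4,10-dimethyl-7-(prop-1-en-2-yl)cyclodecane-3,8-diyl bis[(2Z)-2-methylbut-2-enoate]
Conditions: 23 (3 equiv, toluene stock solution), Et3N (1.5 equiv), toluene, 70 °C
Reagents that add atoms: none
Why: Yamaguchi-type mixed-anhydride esterification acylates the hindered C3 hydroxyl with retention at C3 and without a nucleophilic catalyst that would isomerise the angeloyl group, which completes the target.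

**Compound list**

1 | 3-[(tert-butyldimethylsilyl)oxy]propan-1-ol | OCCCO[Si](C)(C)C(C)(C)C | starting material
2 | 3-[(tert-butyldimethylsilyl)oxy]propanal | O=CCCO[Si](C)(C)C(C)(C)C | intermediate
3 | ethyl 2-[bis(2,2,2-trifluoroethoxy)phosphoryl]propanoate | CCOC(=O)C(C)P(=O)(OCC(F)(F)F)OCC(F)(F)F | starting material
4 | potassium phosphonate carbanion of 3 (not isolated) | CCOC(=O)[C-](C)P(=O)(OCC(F)(F)F)OCC(F)(F)F.[K+] | intermediate
5 | ethyl (2Z)-5-[(tert-butyldimethylsilyl)oxy]-2-methylpent-2-enoate | CCOC(=O)/C(C)=C\CCO[Si](C)(C)C(C)(C)C | intermediate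
6 | (2Z)-5-[(tert-butyldimethylsilyl)oxy]-2-methylpent-2-en-1-ol | OC/C(C)=C\CCO[Si](C)(C)C(C)(C)C | intermediate
7 | [(2S,3R)-3-{2-[(tert-butyldimethylsilyl)oxy]ethyl}-2-methyloxiran-2-yl]methanol | OC[C@]1(C)O[C@@H]1CCO[Si](C)(C)C(C)(C)C | intermediate
8 | (2R,3R)-3-{2-[(tert-butyldimethylsilyl)oxy]ethyl}-2-methyloxirane-2-carbaldehyde | O=C[C@]1(C)O[C@@H]1CCO[Si](C)(C)C(C)(C)C | intermediate
9 | vinylmagnesium bromide | C=C[Mg]Br | starting material
10 | bromomagnesium (1S)-1-[(2R,3R)-3-{2-[(tert-butyldimethylsilyl)oxy]ethyl}-2-methyloxiran-2-yl]prop-2-en-1-olate (not isolated) | C=C[C@H](O[Mg]Br)[C@]1(C)O[C@@H]1CCO[Si](C)(C)C(C)(C)C | intermediate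
11 | (1S)-1-[(2R,3R)-3-{2-[(tert-butyldimethylsilyl)oxy]ethyl}-2-methyloxiran-2-yl]prop-2-en-1-yl acetate | C=C[C@H](OC(C)=O)[C@]1(C)O[C@@H]1CCO[Si](C)(C)C(C)(C)C | intermediate
12 | ozonide of 11: (R)-[(2R,3R)-3-{2-[(tert-butyldimethylsilyl)oxy]ethyl}-2-methyloxiran-2-yl](1,2,4-trioxolan-3-yl)methyl acetate, trioxolane carbon unassigned (not isolated) | C1OOC(O1)[C@H](OC(C)=O)[C@]2(C)O[C@@H]2CCO[Si](C)(C)C(C)(C)C | intermediate
13 | (1R)-1-[(2R,3R)-3-{2-[(tert-butyldimethylsilyl)oxy]ethyl}-2-methyloxiran-2-yl]-2-oxoethyl acetate | O=C[C@H](OC(C)=O)[C@]1(C)O[C@@H]1CCO[Si](C)(C)C(C)(C)C | intermediate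
14 | 3-[(4-methoxybenzyl)oxy]propan-1-ol | OCCCOCc1ccc(OC)cc1 | starting material
15 | 3-[(4-methoxybenzyl)oxy]propanal | O=CCCOCc1ccc(OC)cc1 | intermediate
16 | 1-({[(3Z)-4-iodopent-3-en-1-yl]oxy}methyl)-4-methoxybenzene | I/C(C)=C\CCOCc1ccc(OC)cc1 | intermediate
17 | 2-(chloromethyl)-4,4,5,5-tetramethyl-1,3,2-dioxaborolane | ClCB1OC(C)(C)C(C)(C)O1 | starting material
18 | {5-[(4-methoxybenzyl)oxy]pent-2-en-2-yl}lithium, lithium cis to the chain (not isolated) | [Li]/C(C)=C\CCOCc1ccc(OC)cc1 | intermediate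
19 | lithium (chloromethyl)(alkenyl)pinacolboronate complex from 17 and 18 (not isolated) | [Li+].ClC[B-]1(OC(C)(C)C(C)(C)O1)/C(C)=C\CCOCc1ccc(OC)cc1 | intermediate
20 | 2-[(2Z)-5-[(4-methoxybenzyl)oxy]-2-methylpent-2-en-1-yl]-4,4,5,5-tetramethyl-1,3,2-dioxaborolane | CC1(C)OB(C/C(C)=C\CCOCc2ccc(OC)cc2)OC1(C)C | intermediate
21 | coupling product: chain C5–C3 with 5-O-PMB; (7R)-isopropenyl; (8S)-OH; (9S)-OAc; (1R,10R)-1,10-oxirane (10-methyl); 3-O-TBS | COc1ccc(COCC[C@H](C(C)=C)[C@H](O)[C@H](OC(C)=O)[C@]2(C)O[C@@H]2CCO[Si](C)(C)C(C)(C)C)cc1 | intermediate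
22 | angelic acid, (2Z)-2-methylbut-2-enoic acid | C/C=C(/C)C(=O)O | starting material
23 | (2Z)-2-methylbut-2-enoic 2,4,6-trichlorobenzoic anhydride | C/C=C(/C)C(=O)OC(=O)c1c(Cl)cc(Cl)cc1Cl | intermediate
24 | 8-O-angeloyl ester of 21 (1R,7R,8S,9S,10R) | COc1ccc(COCC[C@H](C(C)=C)[C@H](OC(=O)/C(C)=C\C)[C@H](OC(C)=O)[C@]2(C)O[C@@H]2CCO[Si](C)(C)C(C)(C)C)cc1 | intermediate
25 | C5 primary alcohol (8-O-angeloyl; 9-OAc; 1,10-oxirane; 3-O-TBS; 1R,7R,8S,9S,10R) | OCC[C@H](C(C)=C)[C@H](OC(=O)/C(C)=C\C)[C@H](OC(C)=O)[C@]1(C)O[C@@H]1CCO[Si](C)(C)C(C)(C)C | intermediate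
26 | C5 aldehyde (8-O-angeloyl; 9-OAc; 1,10-oxirane; 3-O-TBS; 1R,7R,8S,9S,10R) | O=CC[C@H](C(C)=C)[C@H](OC(=O)/C(C)=C\C)[C@H](OC(C)=O)[C@]1(C)O[C@@H]1CCO[Si](C)(C)C(C)(C)C | intermediate
27 | (4Z)-alkenyl iodide, iodine on C4 cis to C6 (8-O-angeloyl; 9-OAc; 1,10-oxirane; 3-O-TBS; 1R,7R,8S,9S,10R) | I/C(C)=C\C[C@H](C(C)=C)[C@H](OC(=O)/C(C)=C\C)[C@H](OC(C)=O)[C@]1(C)O[C@@H]1CCO[Si](C)(C)C(C)(C)C | intermediate
28 | C3 primary alcohol of the (4Z)-alkenyl iodide (1R,7R,8S,9S,10R) | I/C(C)=C\C[C@H](C(C)=C)[C@H](OC(=O)/C(C)=C\C)[C@H](OC(C)=O)[C@]1(C)O[C@@H]1CCO | intermediate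
29 | (4Z)-alkenyl iodide C3 aldehyde, precursor of the ring closure (1R,7R,8S,9S,10R) | I/C(C)=C\C[C@H](C(C)=C)[C@H](OC(=O)/C(C)=C\C)[C@H](OC(C)=O)[C@]1(C)O[C@@H]1CC=O | intermediate
30 | alkenylchromium dichloride from 29, trivalent chromium on C4 (not isolated) | Cl[Cr](Cl)/C(C)=C\C[C@H](C(C)=C)[C@H](OC(=O)/C(C)=C\C)[C@H](OC(C)=O)[C@]1(C)O[C@@H]1CC=O | intermediate
31 | (1R,3S,4Z,7R,8S,9S,10R)-9-acetoxy-1,10-epoxy-3-hydroxy-4,10-dimethyl-7-(prop-1-en-2-yl)cyclodec-4-en-8-yl (2Z)-2-methylbut-2-enoate | C=C(C)[C@H]1C/C=C(C)\[C@@H](O)C[C@H]2O[C@@]2(C)[C@@H](OC(C)=O)[C@H]1OC(=O)/C(C)=C\C | intermediate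
32 | (1R,3S,4R,5S,7R,8S,9S,10R)-9-acetoxy-1,10:4,5-diepoxy-3-hydroxy-4,10-dimethyl-7-(prop-1-en-2-yl)cyclodecan-8-yl (2Z)-2-methylbut-2-enoate | C=C(C)[C@H]1C[C@@H]2O[C@]2(C)[C@@H](O)C[C@H]2O[C@@]2(C)[C@@H](OC(C)=O)[C@H]1OC(=O)/C(C)=C\C | intermediate
33 | (1R,3S,4S,5S,7R,8S,9S,10R)-9-acetoxy-1,10:4,5-diepoxy-4,10-dimethyl-7-(prop-1-en-2-yl)cyclodecane-3,8-diyl bis[(2Z)-2-methylbut-2-enoate] (CNP0220329.1) | C=C(C)[C@H]1C[C@@H]2O[C@]2(C)[C@@H](OC(=O)/C(C)=C\C)C[C@H]2O[C@@]2(C)[C@@H](OC(C)=O)[C@H]1OC(=O)/C(C)=C\C | target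

**Step count and risks**

Total step count: 21. Longest linear sequence: 17 steps (steps 1–7, then 11, then 13–21); steps 8–10 make the boronate and step 12 makes the acylating agent used in steps 13 and 21.

Steps most likely to fail:

1. Step 19. The ring closure may show poor facial selectivity at the aldehyde, or favour the Si face, so that the C3 epimer accompanies or replaces 31. The fallback sets out from 31 as obtained, of whatever C3 composition, and comes back at 31; it sets C3 by reagent-controlled hydride delivery instead of during carbon–carbon bond formation. Dess–Martin oxidation (pyridine, CH2Cl2) would give the ten-membered (4Z)-cyclodec-4-en-3-one F1. Reduction with catecholborane and (R)-1-methyl-3,3-diphenyl-tetrahydro-1H,3H-pyrrolo[1,2-c][1,3,2]oxazaborole (20 mol%) in toluene at −78 °C treats the α-branched alkenyl side as the large group and should return 31 with the 3S configuration, without hydroborating the isopropenyl group.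

2. Step 20. The peracid may also attack the isopropenyl group, and face selectivity at C4=C5 may be incomplete. The fallback sets out from 31 and comes back at 33; it replaces peripheral peracid attack by metal-bound oxygen delivery on the C3 epimer, followed by inversion. Oxidation as above gives the enone F1, and reduction with catecholborane and the (S)-oxazaborolidine gives the 3R allylic alcohol F2. VO(acac)2 with t-BuOOH in CH2Cl2 epoxidises only the alkene next to the vanadium-bound hydroxyl and, as in eight- and nine-membered (Z)-cycloalk-2-enols, delivers oxygen cis to it, which should give the (3R)-diepoxy alcohol F3 carrying the 4,5-oxirane of the target. Mitsunobu esterification with angelic acid 22 (PPh3, diisopropyl azodicarboxylate, toluene) then inverts C3 and gives 33 directly.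

3. Step 6. The Grignard addition may show poor facial selectivity, because partial chelation between the carbonyl and oxirane oxygens leads to the syn carbinol. The fallback sets out from 8 and comes back at 11; it sets C9 by hydride reduction of a ketone instead of by carbon–carbon bond formation. Addition of 9 with aqueous quench gives the vinyl carbinol F4 as a mixture at the carbinol carbon. Dess–Martin oxidation gives the epoxy vinyl ketone F5. Zn(BH4)2 in Et2O at −20 °C reduces it in the 1,2-sense through a chelate of the carbonyl and oxirane oxygens, with hydride entering away from the neighbouring oxirane carbon, and should give the anti (1S) carbinol F6. Acetylation (Ac2O, pyridine, DMAP) returns 11.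

**Further compounds**

F1 | step 19 | (1R,4Z,7R,8S,9S,10R)-9-acetoxy-1,10-epoxy-4,10-dimethyl-3-oxo-7-(prop-1-en-2-yl)cyclodec-4-en-8-yl (2Z)-2-methylbut-2-enoate | C=C(C)[C@H]1C/C=C(C)\C(=O)C[C@H]2O[C@@]2(C)[C@@H](OC(C)=O)[C@H]1OC(=O)/C(C)=C\C
F2 | step 20 | (3R) epimer of 31: (1R,3R,4Z,7R,8S,9S,10R)-9-acetoxy-1,10-epoxy-3-hydroxy-4,10-dimethyl-7-(prop-1-en-2-yl)cyclodec-4-en-8-yl (2Z)-2-methylbut-2-enoate | C=C(C)[C@H]1C/C=C(C)\[C@H](O)C[C@H]2O[C@@]2(C)[C@@H](OC(C)=O)[C@H]1OC(=O)/C(C)=C\C
F3 | step 20 | (3R) epimer of 32: (1R,3R,4R,5S,7R,8S,9S,10R)-9-acetoxy-1,10:4,5-diepoxy-3-hydroxy-4,10-dimethyl-7-(prop-1-en-2-yl)cyclodecan-8-yl (2Z)-2-methylbut-2-enoate | C=C(C)[C@H]1C[C@@H]2O[C@]2(C)[C@H](O)C[C@H]2O[C@@]2(C)[C@@H](OC(C)=O)[C@H]1OC(=O)/C(C)=C\C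
F4 | step 6 | 1-[(2S,3R)-3-{2-[(tert-butyldimethylsilyl)oxy]ethyl}-2-methyloxiran-2-yl]prop-2-en-1-ol, mixture at the carbinol carbon | C=CC(O)[C@]1(C)O[C@@H]1CCO[Si](C)(C)C(C)(C)C
F5 | step 6 | 1-[(2R,3R)-3-{2-[(tert-butyldimethylsilyl)oxy]ethyl}-2-methyloxiran-2-yl]prop-2-en-1-one | C=CC(=O)[C@]1(C)O[C@@H]1CCO[Si](C)(C)C(C)(C)C
F6 | step 6 | (1S)-1-[(2S,3R)-3-{2-[(tert-butyldimethylsilyl)oxy]ethyl}-2-methyloxiran-2-yl]prop-2-en-1-ol | C=C[C@H](O)[C@]1(C)O[C@@H]1CCO[Si](C)(C)C(C)(C)C
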